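**Retrosynthetic overview**

1. Numbering: C1 = benzylic CH2, C2 = CH(OAc), C3–C6 = (CH2)4, C7 = CH(OH), C8 = C=O, C9–C13 = pentyl. Target 21 comes from the tris-silyl ether 20 by one global desilylation.
2. Key disconnection C4–C5, the centre of the (CH2)4 tether: a Ni-electrocatalytic doubly decarboxylative union of two primary carbons of like polarity (redox-active esters 9 + 19). The enabling feature is the 1,6-dioxygenated array C2(O)···C7(O): C4 and C5 each lie γ to a carbinol carbon, so each half is a 4-oxygenated butanoic acid (γ-lactone retron) whose carboxyl group is a traceless radical precursor.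
3. East half 9 (C5–C13): from (R)-5-oxotetrahydrofuran-2-carboxylic acid 1 (C7 bought) by Weinreb amide formation, lactone opening/silylation and pentyl Grignard addition.
4. West half 19 (aryl, C1–C4): from 5-bromoresorcinol 10 and (R)-1,2-epoxy-5-hexene 12 (C2 bought) by Cu-catalysed aryl Grignard opening/acetylation and alkene-to-acid cleavage.
5. Rings: none is formed. The resorcinol ring is bought intact; the γ-lactone of 1 is a temporary ring, opened in step 2.

Key step: step 10

Remark: both stereocentres read as (R) from the SMILES (C2 and C7 in the numbering above); compounds 1, 6, 10 and 12 are taken as catalogue materials.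

**Route**

Step 1
Reactants: 1 (R)-5-oxotetrahydrofuran-2-carboxylic acid
Product: 2 (R)-N-methoxy-N-methyl-5-oxotetrahydrofuran-2-carboxamide
Conditions: MeNHOMe·HCl, EDC·HCl, N-methylmorpholine, CH2Cl2, 0 °C → rt
Reagents that add atoms: N,O-dimethylhydroxylamine hydrochloride, CNOC.Cl
Why: Carbodiimide amidation (Weinreb amide formation) of the free acid should leave the γ-lactone untouched, and the α-acyloxy stereocentre (C7 of the target, bought as R) should not racemise under these non-basic conditions.

Step 2
Reactants: 2 (R)-N-methoxy-N-methyl-5-oxotetrahydrofuran-2-carboxamide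
Product: 5 (R)-4-[(tert-butyldimethylsilyl)oxy]-5-[methoxy(methyl)amino]-5-oxopentanoic acid, via potassium hydroxy carboxylate 3 (not isolated), via bis-silylated ester 4 (not isolated)
Conditions: (i) KOH (1.05 equiv), THF/H2O, 0 °C → rt, evaporate to dryness; (ii) TBSCl, imidazole, DMF, rt; (iii) K2CO3, MeOH/THF/H2O, rt, then aq. KHSO4 to pH 4
Reagents that add atoms: potassium hydroxide, [K+].[OH-]; tert-butyldimethylsilyl chloride, CC(C)(C)[Si](C)(C)Cl
Why: Saponification, exhaustive silylation and selective solvolysis of the labile silyl ester is the standard way to unmask a γ-lactone as a 4-silyloxy acid; the Weinreb amide is much less electrophilic than the lactone and its α-proton is not removed by cold hydroxide, so the (R) centre should be retained.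

Step 3
Reactants: 5 (R)-4-[(tert-butyldimethylsilyl)oxy]-5-[methoxy(methyl)amino]-5-oxopentanoic acid; 6 pentylmagnesium bromide
Product: 8 (R)-4-[(tert-butyldimethylsilyl)oxy]-5-oxodecanoic acid, via tetrahedral magnesium adduct 7 (not isolated)
Conditions: 6 (2.5 equiv), THF, −20 → 0 °C; sat. aq. NH4Cl, then 1 M HCl to pH 4 at 0 °C
Reagents that add atoms: none
Why: Weinreb ketone synthesis: the first equivalent of Grignard reagent only converts the acid into an unreactive carboxylate, the second adds to the amide to give the stable chelate 7, which releases the ketone only on quench, so neither over-addition nor epimerisation of the α-silyloxy centre is expected.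

Step 4
Reactants: 8 (R)-4-[(tert-butyldimethylsilyl)oxy]-5-oxodecanoic acid
Product: 9 1,3-dioxoisoindolin-2-yl (R)-4-[(tert-butyldimethylsilyl)oxy]-5-oxodecanoate
Conditions: N-hydroxyphthalimide, DIC, DMAP (cat.), CH2Cl2, rt
Reagents that add atoms: N-hydroxyphthalimide, ON1C(=O)c2ccccc2C1=O
Why: Steglich-type esterification with N-hydroxyphthalimide should give the redox-active ester under neutral conditions that leave the α-silyloxy ketone untouched.

Step 5
Reactants: 10 5-bromobenzene-1,3-diol (5-bromoresorcinol)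
Product: 11 1-bromo-3,5-bis(triisopropylsilyloxy)benzene
Conditions: TIPSCl, imidazole, DMF, rt
Reagents that add atoms: triisopropylsilyl chloride, CC(C)[Si](Cl)(C(C)C)C(C)C
Why: Standard phenol silylation; triisopropylsilyl aryl ethers should tolerate Grignard formation and the later oxidations, yet fall to fluoride together with the alkyl silyl ether at the end.

Step 6
Reactants: 11 1-bromo-3,5-bis(triisopropylsilyloxy)benzene; 12 (R)-2-(but-3-en-1-yl)oxirane [(R)-1,2-epoxy-5-hexene]
Product: 15 (R)-1-[3,5-bis(triisopropylsilyloxy)phenyl]hex-5-en-2-yl acetate, via arylmagnesium bromide 13 (not isolated), via bromomagnesium alkoxide 14 (not isolated)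
Conditions: (i) Mg, THF, 45 °C; (ii) CuI (10 mol%), 12, THF, −30 → 0 °C; (iii) Ac2O, DMAP (cat.), 0 °C → rt
Reagents that add atoms: acetic anhydride, CC(=O)OC(C)=O
Why: Copper-catalysed SN2 opening of the terminal epoxide by the aryl Grignard reagent occurs at the unsubstituted carbon, so the purchased (R) carbinol centre (C2 of the target) is untouched, and the magnesium alkoxide is acetylated in the same flask.

Step 7
Reactants: 15 (R)-1-[3,5-bis(triisopropylsilyloxy)phenyl]hex-5-en-2-yl acetate
Product: 17 (R)-1-[3,5-bis(triisopropylsilyloxy)phenyl]-5-oxopentan-2-yl acetate, via vicinal diol 16 (not isolated)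
Conditions: OsO4 (2 mol%), NaIO4, 2,6-lutidine, dioxane/H2O (3:1), rt
Reagents that add atoms: osmium tetroxide (catalytic oxygen carrier), O=[Os](=O)(=O)=O; sodium periodate (terminal oxidant), [Na+].[O-]I(=O)(=O)=O
Why: Lemieux–Johnson oxidation (catalytic dihydroxylation, then periodate cleavage of diol 16) excises the terminal CH2 and leaves the future carboxyl carbon as an aldehyde; the remote stereocentre is not involved.

Step 8
Reactants: 17 (R)-1-[3,5-bis(triisopropylsilyloxy)phenyl]-5-oxopentan-2-yl acetate
Product: 18 (R)-4-acetoxy-5-[3,5-bis(triisopropylsilyloxy)phenyl]pentanoic acid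
Conditions: NaClO2, NaH2PO4, 2-methyl-2-butene (excess), t-BuOH/H2O, 0 °C → rt
Reagents that add atoms: sodium chlorite, [Na+].[O-]Cl=O
Why: Pinnick oxidation converts the aldehyde into the acid under mildly acidic conditions that spare the acetate and the aryl silyl ethers, the alkene scavenger intercepting hypochlorous acid before it can chlorinate the electron-rich ring.

Step 9
Reactants: 18 (R)-4-acetoxy-5-[3,5-bis(triisopropylsilyloxy)phenyl]pentanoic acid
Product: 19 1,3-dioxoisoindolin-2-yl (R)-4-acetoxy-5-[3,5-bis(triisopropylsilyloxy)phenyl]pentanoate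
Conditions: N-hydroxyphthalimide, DIC, DMAP (cat.), CH2Cl2, rt
Reagents that add atoms: N-hydroxyphthalimide, ON1C(=O)c2ccccc2C1=O
Why: The same Steglich-type activation as in step 4 should give the second redox-active ester without touching the acetate or the silyl ethers.

Step 10
Reactants: 9 1,3-dioxoisoindolin-2-yl (R)-4-[(tert-butyldimethylsilyl)oxy]-5-oxodecanoate (3 equiv); 19 1,3-dioxoisoindolin-2-yl (R)-4-acetoxy-5-[3,5-bis(triisopropylsilyloxy)phenyl]pentanoate (1 equiv)
Product: 20 (2R,7R)-1-[3,5-bis(triisopropylsilyloxy)phenyl]-7-[(tert-butyldimethylsilyl)oxy]-8-oxotridecan-2-yl acetate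
Conditions: NiCl2·6H2O (20 mol%), 2,2′:6′,2″-terpyridine (20 mol%), AgNO3 (0.3 equiv), NMP, Mg(+)/RVC(−), constant current, rt; dilute aq. HCl work-up
Reagents that add atoms: none
Why: Cathodically generated low-valent nickel (at a cathode modified by silver deposited from AgNO3) transfers an electron to each N-acyloxyphthalimide, which fragments to phthalimide anion, CO2 and a primary alkyl radical; the two radicals (C5 from 9, C4 from 19) are captured at nickel and the dialkylnickel species reductively eliminates to forge the C4–C5 σ-bond. The closest known reaction type is the Ni-electrocatalytic doubly decarboxylative C(sp3)–C(sp3) cross-coupling of two aliphatic redox-active esters, which is established for primary–primary unions of oxygenated acids. No ring is closed and no stereocentre is created; C2 and C7 each sit γ to a radical carbon and are carried through unchanged. The step needs cross- over homo-coupling, which is statistical and is secured by using the shorter-sequence ester 9 in threefold excess and removing the symmetrical dimers by chromatography. It also needs chemoselectivity for the redox-active esters over the C8 ketone, the acetate and the silyl ethers, which the mild potential of the sacrificial-anode cell should provide, and the absence of any β-leaving group (all oxygens are γ or further from the radical carbons) excludes β-elimination and 1,2-acyloxy shift.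

Step 11
Reactants: 20 (2R,7R)-1-[3,5-bis(triisopropylsilyloxy)phenyl]-7-[(tert-butyldimethylsilyl)oxy]-8-oxotridecan-2-yl acetate
Product: 21 (2R,7R)-1-(3,5-dihydroxyphenyl)-7-hydroxy-8-oxotridecan-2-yl acetate
Conditions: TBAF, AcOH (1:1, excess), THF, 0 °C → rt
Reagents that add atoms: none
Why: Fluoride-mediated desilylation should remove the two aryl silyl ethers and the α-keto secondary silyl ether in one operation, the acetic acid buffer keeping the medium non-basic so that the acetate stays in place and the α-hydroxy ketone neither epimerises nor undergoes acyloin transposition.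

**Compound list**

1 | (R)-5-oxotetrahydrofuran-2-carboxylic acid | OC(=O)[C@H]1CCC(=O)O1 | starting material
2 | (R)-N-methoxy-N-methyl-5-oxotetrahydrofuran-2-carboxamide | CON(C)C(=O)[C@H]1CCC(=O)O1 | intermediate
3 | potassium (R)-4-hydroxy-5-[methoxy(methyl)amino]-5-oxopentanoate | CON(C)C(=O)[C@@H](CCC(=O)[O-])O.[K+] | intermediate (not isolated)
4 | tert-butyldimethylsilyl (R)-4-[(tert-butyldimethylsilyl)oxy]-5-[methoxy(methyl)amino]-5-oxopentanoate | CON(C)C(=O)[C@@H](CCC(=O)O[Si](C)(C)C(C)(C)C)O[Si](C)(C)C(C)(C)C | intermediate (not isolated)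
5 | (R)-4-[(tert-butyldimethylsilyl)oxy]-5-[methoxy(methyl)amino]-5-oxopentanoic acid | CON(C)C(=O)[C@@H](CCC(=O)O)O[Si](C)(C)C(C)(C)C | intermediate
6 | pentylmagnesium bromide | CCCCC[Mg]Br | starting material
7 | bromomagnesium (4R)-5-(bromomagnesiooxy)-4-[(tert-butyldimethylsilyl)oxy]-5-[methoxy(methyl)amino]decanoate (C5 unassigned) | CCCCCC(O[Mg]Br)(N(C)OC)[C@@H](CCC(=O)O[Mg]Br)O[Si](C)(C)C(C)(C)C | intermediate (not isolated)
8 | (R)-4-[(tert-butyldimethylsilyl)oxy]-5-oxodecanoic acid | CCCCCC(=O)[C@@H](CCC(=O)O)O[Si](C)(C)C(C)(C)C | intermediate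
9 | 1,3-dioxoisoindolin-2-yl (R)-4-[(tert-butyldimethylsilyl)oxy]-5-oxodecanoate | CCCCCC(=O)[C@@H](CCC(=O)ON1C(=O)c2ccccc2C1=O)O[Si](C)(C)C(C)(C)C | intermediate
10 | 5-bromobenzene-1,3-diol | Oc1cc(O)cc(Br)c1 | starting material
11 | 1-bromo-3,5-bis(triisopropylsilyloxy)benzene | Brc1cc(O[Si](C(C)C)(C(C)C)C(C)C)cc(O[Si](C(C)C)(C(C)C)C(C)C)c1 | intermediate
12 | (R)-2-(but-3-en-1-yl)oxirane | C=CCC[C@@H]1CO1 | starting material
13 | [3,5-bis(triisopropylsilyloxy)phenyl]magnesium bromide | Br[Mg]c1cc(O[Si](C(C)C)(C(C)C)C(C)C)cc(O[Si](C(C)C)(C(C)C)C(C)C)c1 | intermediate (not isolated)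
14 | bromomagnesium (R)-1-[3,5-bis(triisopropylsilyloxy)phenyl]hex-5-en-2-olate | C=CCC[C@H](Cc1cc(O[Si](C(C)C)(C(C)C)C(C)C)cc(O[Si](C(C)C)(C(C)C)C(C)C)c1)O[Mg]Br | intermediate (not isolated)
15 | (R)-1-[3,5-bis(triisopropylsilyloxy)phenyl]hex-5-en-2-yl acetate | C=CCC[C@H](Cc1cc(O[Si](C(C)C)(C(C)C)C(C)C)cc(O[Si](C(C)C)(C(C)C)C(C)C)c1)OC(C)=O | intermediate
16 | (2R)-1-[3,5-bis(triisopropylsilyloxy)phenyl]-5,6-dihydroxyhexan-2-yl acetate (C5 epimers) | OCC(O)CC[C@H](Cc1cc(O[Si](C(C)C)(C(C)C)C(C)C)cc(O[Si](C(C)C)(C(C)C)C(C)C)c1)OC(C)=O | intermediate (not isolated)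
17 | (R)-1-[3,5-bis(triisopropylsilyloxy)phenyl]-5-oxopentan-2-yl acetate | O=CCC[C@H](Cc1cc(O[Si](C(C)C)(C(C)C)C(C)C)cc(O[Si](C(C)C)(C(C)C)C(C)C)c1)OC(C)=O | intermediate
18 | (R)-4-acetoxy-5-[3,5-bis(triisopropylsilyloxy)phenyl]pentanoic acid | OC(=O)CC[C@H](Cc1cc(O[Si](C(C)C)(C(C)C)C(C)C)cc(O[Si](C(C)C)(C(C)C)C(C)C)c1)OC(C)=O | intermediate
19 | 1,3-dioxoisoindolin-2-yl (R)-4-acetoxy-5-[3,5-bis(triisopropylsilyloxy)phenyl]pentanoate | O=C(CC[C@H](Cc1cc(O[Si](C(C)C)(C(C)C)C(C)C)cc(O[Si](C(C)C)(C(C)C)C(C)C)c1)OC(C)=O)ON1C(=O)c2ccccc2C1=O | intermediate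
20 | (2R,7R)-1-[3,5-bis(triisopropylsilyloxy)phenyl]-7-[(tert-butyldimethylsilyl)oxy]-8-oxotridecan-2-yl acetate | CCCCCC(=O)[C@@H](CCCC[C@H](Cc1cc(O[Si](C(C)C)(C(C)C)C(C)C)cc(O[Si](C(C)C)(C(C)C)C(C)C)c1)OC(C)=O)O[Si](C)(C)C(C)(C)C | intermediate
21 | (2R,7R)-1-(3,5-dihydroxyphenyl)-7-hydroxy-8-oxotridecan-2-yl acetate | CCCCCC(=O)[C@H](O)CCCC[C@H](Cc1cc(O)cc(O)c1)OC(C)=O | target

**Step count**

Total: 11 steps. Longest linear sequence: 7 steps (steps 5–11, from 10).

**Steps most likely to fail**

Step 10. The coupling may be eroded by statistical homocoupling, by protodecarboxylation of the radical or alkylnickel intermediates, or by cathodic over-reduction of the α-silyloxy ketone. The fallback differentiates the two halves into nucleophile and electrophile instead of coupling two electrophiles. It sets out from 19: visible-light iododecarboxylation (LiI, cat. PPh3, 456 nm, acetone) should give (S)-1-[3,5-bis(triisopropylsilyloxy)phenyl]-4-iodobutan-2-yl acetate F1 (same spatial arrangement at the carbinol carbon; the descriptor changes because CH2CH2I outranks CH2Ar). LiCl-mediated zinc insertion (Zn dust, THF) should then give {(S)-3-acetoxy-4-[3,5-bis(triisopropylsilyloxy)phenyl]butyl}zinc(II) iodide F2. A nickel-catalysed decarboxylative Negishi-type alkyl–alkyl coupling of F2 with redox-active ester 9 (NiCl2·glyme, 4,4′-di-tert-butyl-2,2′-bipyridine, THF/DMF, rt) forms the same C4–C5 bond and comes back to the route at 20.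

Step 3. Precipitation of the bromomagnesium carboxylate may stall the addition, and forcing it may lead to attack at the carboxylate or enolisation. The fallback masks the carboxyl group during the organometallic step. It sets out from 5: benzylation (BnBr, K2CO3, DMF) should give benzyl (R)-4-[(tert-butyldimethylsilyl)oxy]-5-[methoxy(methyl)amino]-5-oxopentanoate F3. Chemoselective addition of 6 (1.2 equiv, THF, −78 °C) to the chelating Weinreb amide should give benzyl (R)-4-[(tert-butyldimethylsilyl)oxy]-5-oxodecanoate F4. Hydrogenolysis (H2, Pd/C, EtOAc) comes back to the route at 8.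

Step 8. Electrophilic chlorination or oxidation of the electron-rich bis(silyloxy)arene by hypochlorous acid may outrun the scavenger. The fallback carries the carboxyl carbon at the acid oxidation level from the start, so that no oxidation is needed (it replaces steps 6–8). It sets out from 11, used as its Grignard reagent 13. (R)-(5-Oxotetrahydrofuran-2-yl)methyl 4-methylbenzenesulfonate F5 (purchased) is treated with BnOH/NaH (THF, 0 °C); lactone alcoholysis and intramolecular tosylate displacement should give benzyl (R)-3-(oxiran-2-yl)propanoate F6. Copper-catalysed opening of F6 with 13 (CuI cat., THF, −40 °C) should give bromomagnesium benzyl (R)-5-[3,5-bis(triisopropylsilyloxy)phenyl]-4-oxidopentanoate F7, which is trapped cold with Ac2O as benzyl (R)-4-acetoxy-5-[3,5-bis(triisopropylsilyloxy)phenyl]pentanoate F8. Hydrogenolysis (H2, Pd/C, EtOAc) comes back to the route at 18.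

**Further compounds**

F1 | step 10 | (S)-1-[3,5-bis(triisopropylsilyloxy)phenyl]-4-iodobutan-2-yl acetate | ICC[C@H](Cc1cc(O[Si](C(C)C)(C(C)C)C(C)C)cc(O[Si](C(C)C)(C(C)C)C(C)C)c1)OC(C)=O
F2 | step 10 | {(S)-3-acetoxy-4-[3,5-bis(triisopropylsilyloxy)phenyl]butyl}zinc(II) iodide | I[Zn]CC[C@H](Cc1cc(O[Si](C(C)C)(C(C)C)C(C)C)cc(O[Si](C(C)C)(C(C)C)C(C)C)c1)OC(C)=O
F3 | step 3 | benzyl (R)-4-[(tert-butyldimethylsilyl)oxy]-5-[methoxy(methyl)amino]-5-oxopentanoate | CON(C)C(=O)[C@@H](CCC(=O)OCc1ccccc1)O[Si](C)(C)C(C)(C)C
F4 | step 3 | benzyl (R)-4-[(tert-butyldimethylsilyl)oxy]-5-oxodecanoate | CCCCCC(=O)[C@@H](CCC(=O)OCc1ccccc1)O[Si](C)(C)C(C)(C)C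
F5 | step 8 | (R)-(5-oxotetrahydrofuran-2-yl)methyl 4-methylbenzenesulfonate (purchased) | Cc1ccc(cc1)S(=O)(=O)OC[C@H]1CCC(=O)O1
F6 | step 8 | benzyl (R)-3-(oxiran-2-yl)propanoate | O=C(CC[C@@H]1CO1)OCc1ccccc1
F7 | step 8 | bromomagnesium benzyl (R)-5-[3,5-bis(triisopropylsilyloxy)phenyl]-4-oxidopentanoate | O=C(CC[C@H](Cc1cc(O[Si](C(C)C)(C(C)C)C(C)C)cc(O[Si](C(C)C)(C(C)C)C(C)C)c1)O[Mg]Br)OCc1ccccc1
F8 | step 8 | benzyl (R)-4-acetoxy-5-[3,5-bis(triisopropylsilyloxy)phenyl]pentanoate | O=C(CC[C@H](Cc1cc(O[Si](C(C)C)(C(C)C)C(C)C)cc(O[Si](C(C)C)(C(C)C)C(C)C)c1)OC(C)=O)OCc1ccccc1
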